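Readings and results are calculated with made-up constants; noise was put on by code.

**Hidden exit.** The readings show side product and target, so we cannot follow intermediate A directly.

| flask | starting material | reagent | protic impurity | remark | time |
|---|---|---|---|---|---|
| alpha | 0.35 M | 0.367 M | 7 mM | run made earlier |  |
| epsilon | 0.35 M | 0.25 M | 7 mM | run made earlier |  |
| beta | 0.35 M | 0.55 M | 7 mM | run made earlier |  |
| noon | 0.35 M | 0.367 M | 7.00 mM | everything together at the start | 10 d |
| summer | 0.35 M | 0.367 M (fed, over 6.0 d) | 7.00 mM | all else is in the flask from the start; the feed brings no volume worth counting | 10 d |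
| spring | 0.35 M (fed, over 6.0 d) | 0.367 M | 7.00 mM | all else is in the flask from the start; the feed brings no volume worth counting | 10 d |

- alpha (time / d: side product / %, target / %): 1.04: 1.1, 14.5; 2.08: 4.6, 13.0; 3.00: 7.6, 11.6; 4.00: 9.3, 9.7; 5.00: 13.4, 8.6; 6.00: 16.6, 6.6
- epsilon (time / d: side product / %, target / %): 1.04: 0.9, 9.8; 1.67: 1.5, 9.6; 2.50: 3.9, 8.2; 4.00: 7.5, 6.0; 8.00: 17.3, 3.9; 12.0: 23.6, 2.2
- beta (time / d: side product / %, target / %): 1.04: 1.2, 20.5; 1.67: 2.8, 19.0; 2.50: 7.0, 17.2; 4.00: 12.4, 13.9; 8.00: 27.1, 7.6; 12.0: 36.5, 4.4

(readings scatter by 0.5 percentage points)

- which flask leads in amount of side product, in percent of the starting material charged ("all alike" within 1.5 percentage points) (noon / summer / spring / all alike)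
- how much side product is there at the end, in percent of the starting material charged: noon
- how much side product is there at the end, in percent of the starting material charged: summer
- how much side product is there at the end, in percent of the starting material charged: spring

- steps that have been proposed: starting material + reagent <-> target; starting material -> intermediate A; intermediate A -> intermediate B; reagent + intermediate B <-> intermediate C; reagent + intermediate A -> side product; starting material + protic impurity -> quenched substrate

**Even split.** In the proposed steps, intermediate A leaves by itself to intermediate B, or with reagent to side product. We take as the reference level on our scale the reagent level at which both exits run equally, and write reagent as a fraction of the starting material charge. Suppose equal amounts have left intermediate A in the beta and epsilon runs at 12.0 d. Their side product readings, 36.5% and 23.6%, then put this even point at 1.31.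

**One number.** Noon's reagent charge of 1.05 gives 0.444, its split share: the fraction of what leaves intermediate A that ends as side product (a selectivity factor). The epsilon run has 0.352. Its side product, interpolated to 10 d, gives an estimate of 58.1% of the charge having left intermediate A. Taking the same amount for noon, we reckon 25.8% there.

**Its test.** The share does not separate noon from spring. Spring has noon's reagent charge and so its share, yet its starting material arrives over 6.0 d. Summer, midway through its feed, has delivered 0.524, for a share of 0.285. We expect noon to lead.

**The forecast.** It names noon, with 25% for noon, 21.5% for summer and 17.5% for spring, saying of summer: “A forms while reagent is scarce, so much leaks to B”. Its noon lies 0.80 percentage points below ours.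

**The result.** noon leads, with 26.3% against 22.7% for summer and 19.0% for spring, so the forecast held.

    starting material + reagent ⇌ target (K = 0.670 M⁻¹, k = 0.00570 M⁻¹ min⁻¹)
    starting material → intermediate A (k = 1.10 × 10⁻⁴ min⁻¹)
    intermediate A → intermediate B (k = 1.50 × 10⁻⁴ min⁻¹)
    reagent + intermediate B ⇌ intermediate C (K = 0.970 M⁻¹, k = 8.00 × 10⁻⁴ M⁻¹ min⁻¹)
    reagent + intermediate A → side product (k = 4.30 × 10⁻⁴ M⁻¹ min⁻¹)
    starting material + protic impurity → quenched substrate (k = 0.0100 M⁻¹ min⁻¹)

Striking out the step from reagent and intermediate B to intermediate C moves noon to 26.9%. At 10.0 d, noon's side product over side product plus intermediates B and C is 0.445, against our split share of 0.444.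

**Second flask.** With 0.22 M of reagent, the share is 0.323, which gives 18.8%. The computed neighbour holds 18.3%.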